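**Retrosynthetic overview**

Labels: C1 = oxygenated bridgehead (bonded to O7 and to the acyl carbon C9), C2 = gem-dimethyl carbon, C3 = prenyl-bearing methine, C4 = ring CH2, C5 = all-carbon bridgehead with the second prenyl group, C6 = lactone carbonyl, C8 = one-carbon ketone bridge.
The plan rests on the acyloin unit C8(=O)–C1(O7) inside the cyclohexanone ring C1–C2–C3–C4–C5–C8, and on C5 carrying two one-carbon arms (C6, C8) that become identical at the aldehyde level.
The lactone is taken back to its lactol and then to the 1,3-diaxial hydroxy aldehyde; C1–C8 is cut to an acyclic C5 bis-formyl C1/C9 diketone. Forward, the carbocycle forms first and the oxa-bridge second.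
The diketone dialdehyde comes from a tetraol. C1–C9 is made from a C1 aldehyde and an α-lithiated carbamate derived from (R)-2-methylbutanoic acid. C5 comes from diethyl malonate, alkylated first with the hindered C4 iodide and only then with prenyl bromide.
C3 is set by Evans prenylation of an imide of 3,3-dimethylpent-4-enoic acid. Its vinyl group is first cut to C1 and carried as a dimethyl acetal, because a C1 ester would lactonise on to the C4 alcohol.

Key step: step 15

Remark: the carbinol centres formed at C1 and C9 before the global oxidation, and the anomeric centre of the lactol, are expected as mixtures; all are erased later, so they are left undefined in the SMILES.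

**Route**

Step 1
Reactants: 1 3,3-dimethylpent-4-enoic acid; 2 (4R)-4-benzyl-1,3-oxazolidin-2-one
Product: 4 (4R)-4-benzyl-3-(3,3-dimethylpent-4-enoyl)-1,3-oxazolidin-2-one, via mixed pivalic anhydride 3 (not isolated)
Conditions: PivCl, Et3N, THF, −20 °C; then LiCl, 2, −20 °C → rt
Reagents that add atoms: none
Why: N-acylation of the oxazolidinone through a mixed anhydride should be clean because the nucleophile attacks the less hindered of the two anhydride carbonyls.

Step 2
Reactants: 4 (4R)-4-benzyl-3-(3,3-dimethylpent-4-enoyl)-1,3-oxazolidin-2-one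
Product: 6 (4R)-4-benzyl-3-(3,3-dimethyl-4-oxobutanoyl)-1,3-oxazolidin-2-one, via secondary ozonide 5 (not isolated)
Conditions: O3, CH2Cl2, −78 °C; then Me2S, −78 °C → rt
Reagents that add atoms: ozone [O-][O+]=O
Why: Ozonolysis with reductive work-up cuts the only alkene to the non-enolisable C1 aldehyde, and it is placed before any prenyl group is present.

Step 3
Reactants: 6 (4R)-4-benzyl-3-(3,3-dimethyl-4-oxobutanoyl)-1,3-oxazolidin-2-one
Product: 7 (4R)-4-benzyl-3-(4,4-dimethoxy-3,3-dimethylbutanoyl)-1,3-oxazolidin-2-one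
Conditions: HC(OMe)3, TsOH·H2O (cat.), MeOH, rt
Reagents that add atoms: trimethyl orthoformate COC(OC)OC
Why: Acid-catalysed acetalisation with an orthoformate as water scavenger masks C1 in a form that cannot acylate a later C4 alcohol and that survives enolates and hydrides.

Step 4
Reactants: 7 (4R)-4-benzyl-3-(4,4-dimethoxy-3,3-dimethylbutanoyl)-1,3-oxazolidin-2-one; 8 prenyl bromide
Product: 10 (4R)-4-benzyl-3-[(2R)-2-(1,1-dimethoxy-2-methylpropan-2-yl)-5-methylhex-4-enoyl]-1,3-oxazolidin-2-one, via chelated sodium enolate 9 (not isolated)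
Conditions: NaN(SiMe3)2, THF, −78 °C; then 8, −78 → −30 °C
Reagents that add atoms: none
Why: In this Evans asymmetric alkylation the benzyl group of the (R)-auxiliary shields one face of the chelated Z enolate, so the reactive allylic bromide enters from the other face and sets C3 in the spatial arrangement of the target (descriptor R at this stage).

Step 5
Reactants: 10 (4R)-4-benzyl-3-[(2R)-2-(1,1-dimethoxy-2-methylpropan-2-yl)-5-methylhex-4-enoyl]-1,3-oxazolidin-2-one
Product: 11 (2R)-2-(1,1-dimethoxy-2-methylpropan-2-yl)-5-methylhex-4-en-1-ol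
Conditions: LiBH4, MeOH (1 equiv), Et2O, 0 °C → rt; Et3N-washed silica
Reagents that add atoms: none
Why: Reductive cleavage of the imide with methanol-modified borohydride favours the exocyclic carbonyl even for hindered acyl groups, leaves acetal and alkene alone and does not touch C3.

Step 6
Reactants: 11 (2R)-2-(1,1-dimethoxy-2-methylpropan-2-yl)-5-methylhex-4-en-1-ol
Product: 12 (5R)-5-(iodomethyl)-7,7-dimethoxy-2,6,6-trimethylhept-2-ene
Conditions: I2, PPh3, imidazole, CH2Cl2, 0 °C → rt
Reagents that add atoms: iodine II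
Why: Appel-type iodination under imidazole buffering converts the primary alcohol without free acid, which would otherwise close the hydroxy acetal to a cyclic acetal.

Step 7
Reactants: 13 diethyl malonate; 12 (5R)-5-(iodomethyl)-7,7-dimethoxy-2,6,6-trimethylhept-2-ene
Product: 15 diethyl 2-[(2S)-4,4-dimethoxy-3,3-dimethyl-2-(3-methylbut-2-enyl)butyl]propanedioate, via sodium diethyl malonate 14 (not isolated)
Conditions: 13 (3 equiv), NaH, THF/DMF, 0 °C; then 12, 60 °C
Reagents that add atoms: none
Why: In this malonic ester alkylation (SN2) the small unsubstituted malonate anion, used in excess and concentrated, is matched with the β-branched iodide, which is the reason for postponing the C5 prenylation.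

Step 8
Reactants: 15 diethyl 2-[(2S)-4,4-dimethoxy-3,3-dimethyl-2-(3-methylbut-2-enyl)butyl]propanedioate; 8 prenyl bromide
Product: 17 diethyl 2-[(2S)-4,4-dimethoxy-3,3-dimethyl-2-(3-methylbut-2-enyl)butyl]-2-(3-methylbut-2-enyl)propanedioate, via sodium malonate enolate 16 (not isolated)
Conditions: NaH, THF/DMF, 0 °C; then 8, rt
Reagents that add atoms: none
Why: A second malonate alkylation with a highly reactive allylic bromide builds the quaternary and still prochiral C5.

Step 9
Reactants: 17 diethyl 2-[(2S)-4,4-dimethoxy-3,3-dimethyl-2-(3-methylbut-2-enyl)butyl]-2-(3-methylbut-2-enyl)propanedioate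
Product: 18 diethyl 2-[(2S)-3,3-dimethyl-2-(3-methylbut-2-enyl)-4-oxobutyl]-2-(3-methylbut-2-enyl)propanedioate
Conditions: TsOH·H2O (cat.), acetone/H2O, rt
Reagents that add atoms: water O
Why: Mild acid hydrolysis of the dimethyl acetal frees the non-enolisable C1 aldehyde under conditions that esters and trisubstituted alkenes tolerate.

Step 10
Reactants: 19 (2R)-2-methylbutanoic acid
Product: 20 (2R)-2-methylbutan-1-ol
Conditions: LiAlH4, Et2O, 0 °C → rt
Reagents that add atoms: none
Why: Hydride reduction of the carboxylate does not involve the C–H bond of the stereocentre, so its configuration is kept.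

Step 11
Reactants: 20 (2R)-2-methylbutan-1-ol
Product: 21 (2R)-2-methylbutyl N,N-diisopropylcarbamate
Conditions: iPr2NCOCl, Et3N, CH2Cl2, reflux
Reagents that add atoms: N,N-diisopropylcarbamoyl chloride CC(C)N(C(C)C)C(=O)Cl
Why: O-carbamoylation installs the directing and dipole-stabilising group needed to turn the future C9 into a carbanion.

Step 12
Reactants: 21 (2R)-2-methylbutyl N,N-diisopropylcarbamate; 18 diethyl 2-[(2S)-3,3-dimethyl-2-(3-methylbut-2-enyl)-4-oxobutyl]-2-(3-methylbut-2-enyl)propanedioate
Product: 23 diethyl 2-[(2S,6R)-5-(diisopropylcarbamoyloxy)-4-hydroxy-3,3,6-trimethyl-2-(3-methylbut-2-enyl)octyl]-2-(3-methylbut-2-enyl)propanedioate, via lithiated carbamate 22 (not isolated)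
Conditions: 21, s-BuLi, TMEDA, Et2O, −78 °C; then 18, −78 °C; AcOH quench at −78 °C
Reagents that add atoms: none
Why: Carbamate-directed α-lithiation removes a C9 proton and not the tertiary one next to it, and the carbanion should add to the aldehyde far faster than to the hindered quaternary malonate esters, forming C1–C9 with both oxygens in place as inconsequential carbinol mixtures.

Step 13
Reactants: 23 diethyl 2-[(2S,6R)-5-(diisopropylcarbamoyloxy)-4-hydroxy-3,3,6-trimethyl-2-(3-methylbut-2-enyl)octyl]-2-(3-methylbut-2-enyl)propanedioate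
Product: 24 2-[(2S,6R)-4,5-dihydroxy-3,3,6-trimethyl-2-(3-methylbut-2-enyl)octyl]-2-(3-methylbut-2-enyl)propane-1,3-diol
Conditions: LiAlH4, THF, 0 °C → reflux
Reagents that add atoms: none
Why: Exhaustive hydride reduction takes both esters to CH2OH and cleaves the carbamate in the same operation, while isolated alkenes and both stereocentres are inert.

Step 14
Reactants: 24 2-[(2S,6R)-4,5-dihydroxy-3,3,6-trimethyl-2-(3-methylbut-2-enyl)octyl]-2-(3-methylbut-2-enyl)propane-1,3-diol
Product: 25 2-[(2S,6R)-3,3,6-trimethyl-2-(3-methylbut-2-enyl)-4,5-dioxooctyl]-2-(3-methylbut-2-enyl)propanedial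
Conditions: (COCl)2, DMSO, CH2Cl2, −78 °C; then iPr2NEt, −78 → −30 °C; cold pH 7 buffer; used at once
Reagents that add atoms: none
Why: In the Swern oxidation all four alcohols are activated before base is added, so no β-hydroxy aldehyde prone to retro-aldol is exposed, activated DMSO takes 1,2-diols to 1,2-diketones without C–C cleavage, and a hindered amine at low temperature spares the centre next to C9.

Step 15
Reactants: 25 2-[(2S,6R)-3,3,6-trimethyl-2-(3-methylbut-2-enyl)-4,5-dioxooctyl]-2-(3-methylbut-2-enyl)propanedial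
Product: 27 (1R,3S,5S)-7-hydroxy-4,4-dimethyl-1,3-bis(3-methylbut-2-enyl)-5-[(2R)-2-methylbutanoyl]-6-oxabicyclo[3.2.1]octan-8-one, via hydroxy aldehyde 26 (not isolated)
Conditions: 2-(pentafluorophenyl)-6,7-dihydro-5H-pyrrolo[2,1-c][1,2,4]triazol-2-ium tetrafluoroborate (20 mol %), iPr2NEt (20 mol %), toluene (0.02 M), 4 Å molecular sieves, rt → 40 °C
Reagents that add atoms: none
Why: The carbene freed from the triazolium salt adds to one formyl group of 25, a proton shift gives the Breslow enaminol, its nucleophilic carbon (C8) attacks the C1 carbonyl, which the neighbouring C9 carbonyl activates, and loss of the carbene leaves the C8 ketone and the tertiary C1 alcohol of 26. The closest known reaction is the intramolecular crossed aldehyde–ketone benzoin cyclisation with triazolylidene catalysts, of which desymmetrising versions exist. The carbocycle C1–C2–C3–C4–C5–C8 closes 6-exo-trig, whereas attack on C9 would need a seven-membered ring, and the oxa-bridge then closes 5-exo-trig when the C1 hydroxyl adds to the remaining formyl carbon C6. C5 is set by the choice between the two diastereotopic formyl groups: in a chair transition state anchored by the equatorial C3 prenyl group the larger C5 prenyl group also lies equatorial, so the formyl group that reacts is the one that leaves its partner axial. C1 is set with the bulky acyl group equatorial and the oxygen axial, and because benzoin addition is reversible any other isomer can revert, while only the isomer with hydroxyl and formyl group 1,3-diaxial is withdrawn as lactol 27, whose anomeric centre is uncontrolled and is erased in step 16. The step also needs the centre next to C9 and both formyl groups to survive, which is why only a catalytic amount of a weak amine base, an aprotic solvent, molecular sieves and high dilution are used.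

Step 16
Reactants: 27 (1R,3S,5S)-7-hydroxy-4,4-dimethyl-1,3-bis(3-methylbut-2-enyl)-5-[(2R)-2-methylbutanoyl]-6-oxabicyclo[3.2.1]octan-8-one
Product: 28 (1S,3S,5S)-4,4-dimethyl-1,3-bis(3-methylbut-2-enyl)-5-[(2R)-2-methylbutanoyl]-6-oxabicyclo[3.2.1]octane-7,8-dione
Conditions: Dess–Martin periodinane, CH2Cl2, rt
Reagents that add atoms: none
Why: Dess–Martin oxidation copes with the hindered lactol C–H next to quaternary C5 and gives the lactone without touching alkenes, ketones or any stereocentre.

**Compound list**

1 | 3,3-dimethylpent-4-enoic acid | C=CC(C)(C)CC(=O)O | starting material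
2 | (4R)-4-benzyl-1,3-oxazolidin-2-one | O=C1N[C@H](Cc2ccccc2)CO1 | starting material
3 | 3,3-dimethylpent-4-enoic pivalic anhydride | C=CC(C)(C)CC(=O)OC(=O)C(C)(C)C | intermediate
4 | (4R)-4-benzyl-3-(3,3-dimethylpent-4-enoyl)-1,3-oxazolidin-2-one | C=CC(C)(C)CC(=O)N1[C@H](Cc2ccccc2)COC1=O | intermediate
5 | secondary ozonide (1,2,4-trioxolane) of 4 | CC(C)(CC(=O)N1[C@H](Cc2ccccc2)COC1=O)C3OCOO3 | intermediate
6 | (4R)-4-benzyl-3-(3,3-dimethyl-4-oxobutanoyl)-1,3-oxazolidin-2-one | CC(C)(C=O)CC(=O)N1[C@H](Cc2ccccc2)COC1=O | intermediate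
7 | (4R)-4-benzyl-3-(4,4-dimethoxy-3,3-dimethylbutanoyl)-1,3-oxazolidin-2-one | COC(OC)C(C)(C)CC(=O)N1[C@H](Cc2ccccc2)COC1=O | intermediate
8 | prenyl bromide (1-bromo-3-methylbut-2-ene) | CC(C)=CCBr | starting material
9 | Z sodium enolate of 7 | [Na+].COC(OC)C(C)(C)/C=C(\[O-])N1[C@H](Cc2ccccc2)COC1=O | intermediate
10 | (4R)-4-benzyl-3-[(2R)-2-(1,1-dimethoxy-2-methylpropan-2-yl)-5-methylhex-4-enoyl]-1,3-oxazolidin-2-one | COC(OC)C(C)(C)[C@@H](CC=C(C)C)C(=O)N1[C@H](Cc2ccccc2)COC1=O | intermediate
11 | (2R)-2-(1,1-dimethoxy-2-methylpropan-2-yl)-5-methylhex-4-en-1-ol | COC(OC)C(C)(C)[C@@H](CC=C(C)C)CO | intermediate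
12 | (5R)-5-(iodomethyl)-7,7-dimethoxy-2,6,6-trimethylhept-2-ene | COC(OC)C(C)(C)[C@@H](CC=C(C)C)CI | intermediate
13 | diethyl malonate | CCOC(=O)CC(=O)OCC | starting material
14 | sodium salt of diethyl malonate | [Na+].CCOC(=O)[CH-]C(=O)OCC | intermediate
15 | diethyl 2-[(2S)-4,4-dimethoxy-3,3-dimethyl-2-(3-methylbut-2-enyl)butyl]propanedioate | COC(OC)C(C)(C)[C@@H](CC=C(C)C)CC(C(=O)OCC)C(=O)OCC | intermediate
16 | sodium enolate of 15 | [Na+].COC(OC)C(C)(C)[C@@H](CC=C(C)C)C[C-](C(=O)OCC)C(=O)OCC | intermediate
17 | diethyl 2-[(2S)-4,4-dimethoxy-3,3-dimethyl-2-(3-methylbut-2-enyl)butyl]-2-(3-methylbut-2-enyl)propanedioate | COC(OC)C(C)(C)[C@@H](CC=C(C)C)CC(CC=C(C)C)(C(=O)OCC)C(=O)OCC | intermediate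
18 | diethyl 2-[(2S)-3,3-dimethyl-2-(3-methylbut-2-enyl)-4-oxobutyl]-2-(3-methylbut-2-enyl)propanedioate | O=CC(C)(C)[C@@H](CC=C(C)C)CC(CC=C(C)C)(C(=O)OCC)C(=O)OCC | intermediate
19 | (2R)-2-methylbutanoic acid | CC[C@@H](C)C(=O)O | starting material
20 | (2R)-2-methylbutan-1-ol | CC[C@@H](C)CO | intermediate
21 | (2R)-2-methylbutyl N,N-diisopropylcarbamate | CC[C@@H](C)COC(=O)N(C(C)C)C(C)C | intermediate
22 | (2R)-1-lithio-2-methylbutyl N,N-diisopropylcarbamate (TMEDA-solvated, mixture at C9) | CC[C@@H](C)C([Li])OC(=O)N(C(C)C)C(C)C | intermediate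
23 | diethyl 2-[(2S,6R)-5-(diisopropylcarbamoyloxy)-4-hydroxy-3,3,6-trimethyl-2-(3-methylbut-2-enyl)octyl]-2-(3-methylbut-2-enyl)propanedioate (mixture at C1 and C9) | CC[C@@H](C)C(OC(=O)N(C(C)C)C(C)C)C(O)C(C)(C)[C@@H](CC=C(C)C)CC(CC=C(C)C)(C(=O)OCC)C(=O)OCC | intermediate
24 | 2-[(2S,6R)-4,5-dihydroxy-3,3,6-trimethyl-2-(3-methylbut-2-enyl)octyl]-2-(3-methylbut-2-enyl)propane-1,3-diol (mixture at C1 and C9) | CC[C@@H](C)C(O)C(O)C(C)(C)[C@@H](CC=C(C)C)CC(CC=C(C)C)(CO)CO | intermediate
25 | 2-[(2S,6R)-3,3,6-trimethyl-2-(3-methylbut-2-enyl)-4,5-dioxooctyl]-2-(3-methylbut-2-enyl)propanedial | CC[C@@H](C)C(=O)C(=O)C(C)(C)[C@@H](CC=C(C)C)CC(CC=C(C)C)(C=O)C=O | intermediate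
26 | (1R,3S,5S)-3-hydroxy-4,4-dimethyl-1,5-bis(3-methylbut-2-enyl)-3-[(2R)-2-methylbutanoyl]-2-oxocyclohexane-1-carbaldehyde | CC[C@@H](C)C(=O)[C@]1(O)C(=O)[C@@](CC=C(C)C)(C=O)C[C@H](CC=C(C)C)C1(C)C | intermediate
27 | (1R,3S,5S)-7-hydroxy-4,4-dimethyl-1,3-bis(3-methylbut-2-enyl)-5-[(2R)-2-methylbutanoyl]-6-oxabicyclo[3.2.1]octan-8-one (anomeric mixture) | CC[C@@H](C)C(=O)[C@@]12OC(O)[C@@](CC=C(C)C)(C[C@H](CC=C(C)C)C1(C)C)C2=O | intermediate
28 | (1S,3S,5S)-4,4-dimethyl-1,3-bis(3-methylbut-2-enyl)-5-[(2R)-2-methylbutanoyl]-6-oxabicyclo[3.2.1]octane-7,8-dione | CC[C@@H](C)C(=O)[C@@]12OC(=O)[C@@](CC=C(C)C)(C[C@H](CC=C(C)C)C1(C)C)C2=O | target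

**Step count**

Total step count: 16. Longest linear sequence: 14 (steps 1–9 and 12–16).

**Steps most likely to fail**

Step 15.
- The carbene adduct of the malondialdehyde may fragment with loss of a formyl group, or pass hydride to the diketone.
- Bond formation between two carbons that each sit next to a quaternary centre may be too slow.
- The carbene may engage the diketone itself.
- The two formyl groups may be poorly distinguished, and the centre next to C9 may epimerise.
- The fallback replaces the redox-neutral acyl-anion closure by a reductive one and sets out from 25. SmI2 (about 2 equiv, THF, −78 °C) should reduce the 1,2-diketone first, as it is the most easily reduced group. The resulting samarium ketyl or enediolate should add through C1 to a formyl group in a pinacol-type six-ring closure.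
- After the C1 hydroxyl closes on the second formyl group, this gives the C8 carbinol of the lactol F1. Dess–Martin periodinane in excess then oxidises the C8 carbinol and the lactol in one operation, and the route is rejoined at 28.

Step 14.
- The hindered C1 carbinol may be oxidised incompletely.
- A formyl group may be lost from the malondialdehyde during basic work-up.
- The amine may cause epimerisation next to the new diketone.
- The fallback is a staged, amine-free oxidation with chemoselective reagents and sets out from 24. TEMPO (cat.) with PhI(OAc)2 in CH2Cl2 should oxidise only the two primary alcohols and give the dihydroxy dialdehyde F2. IBX in DMSO at rt then takes the secondary 1,2-diol to the diketone without C–C cleavage, rejoining the route at 25.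

Step 7.
- Substitution at a β-branched carbon next to a tert-alkyl group may be slow.
- That would let participation of an acetal oxygen (five-membered oxonium ion, then demethylation) or elimination compete.
- The fallback makes C4–C5 by acylation and deoxygenation instead of SN2 and sets out from 10.
- LiOH/H2O2 (THF/H2O, 0 °C) gives the carboxylic acid F3.
- Meldrum's acid, EDC·HCl and DMAP in CH2Cl2 give the acyl Meldrum's acid F4.
- NaBH4 with AcOH in CH2Cl2 reduces the acyl carbon to CH2 and gives the 5-alkyl Meldrum's acid F5.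
- K2CO3 and 8 in DMF give the 5,5-dialkyl Meldrum's acid F6.
- NaOEt in EtOH opens the ring to the malonic half-ester F7 (as its sodium salt), which is ethylated in the same flask with EtI, rejoining the route at 17.

**Further compounds**

F1 | step 15 | C8 carbinol of lactol 27 (7,8-dihydroxy-6-oxabicyclo[3.2.1]octane, C1, C3 and C5 arranged as in 27, mixture at C6 and C8) | CC[C@@H](C)C(=O)[C@@]12OC(O)[C@@](CC=C(C)C)(C[C@H](CC=C(C)C)C1(C)C)C2O
F2 | step 14 | 2-[(2S,6R)-4,5-dihydroxy-3,3,6-trimethyl-2-(3-methylbut-2-enyl)octyl]-2-(3-methylbut-2-enyl)propanedial | CC[C@@H](C)C(O)C(O)C(C)(C)[C@@H](CC=C(C)C)CC(CC=C(C)C)(C=O)C=O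
F3 | step 7 | (2R)-2-(1,1-dimethoxy-2-methylpropan-2-yl)-5-methylhex-4-enoic acid | COC(OC)C(C)(C)[C@@H](CC=C(C)C)C(=O)O
F4 | step 7 | acyl Meldrum's acid of F3 (enol form) | COC(OC)C(C)(C)[C@@H](CC=C(C)C)C(O)=C1C(=O)OC(C)(C)OC1=O
F5 | step 7 | 5-[(2S)-4,4-dimethoxy-3,3-dimethyl-2-(3-methylbut-2-enyl)butyl]-2,2-dimethyl-1,3-dioxane-4,6-dione | COC(OC)C(C)(C)[C@@H](CC=C(C)C)CC1C(=O)OC(C)(C)OC1=O
F6 | step 7 | 5-[(2S)-4,4-dimethoxy-3,3-dimethyl-2-(3-methylbut-2-enyl)butyl]-2,2-dimethyl-5-(3-methylbut-2-enyl)-1,3-dioxane-4,6-dione | COC(OC)C(C)(C)[C@@H](CC=C(C)C)CC1(CC=C(C)C)C(=O)OC(C)(C)OC1=O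
F7 | step 7 | monoethyl ester of the dialkylmalonic acid corresponding to 17 (mixture at C5) | COC(OC)C(C)(C)[C@@H](CC=C(C)C)CC(CC=C(C)C)(C(=O)OCC)C(=O)O
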